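**Assumption:** positions are given in prostanoid numbering (C1 = ester carbon, C8–C12 = ring, C13–C20 = octadienyl chain); 1, 4 and 12 are bought as the single isomers shown.

## Retrosynthetic overview
1. C7=C8: aldol condensation, dehydration and desilylation join a C8–C20 bromo-cyclopentenone and a C1–C7 (S)-silyloxy enal, two halves of similar size, at the end.
2. Bromo-enone: bromide opening and dehydration of the keto-epoxide of the parent enone. The enone comes from (R)-4-hydroxycyclopent-2-enone by anti 1,2-addition of an acetate enolate (sets C12) and later oxidation of the original carbinol.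
3. ω chain: Z-selective Wittig reaction of the ring-bound acetaldehyde with the ylide made from (Z)-hex-3-en-1-ol.
4. α chain: (S)-5-(hydroxymethyl)butyrolactone supplies C1–C5 and the C4 stereocentre; methylenation, lactone opening and cross-metathesis with crotonaldehyde give the enal.
5. Rings: the only ring is never built; it is carried through from the hydroxycyclopentenone.

## Route

### ω-Chain phosphonium salt

Step 1
Reactants: 1 (Z)-hex-3-en-1-ol
Product: 2 (Z)-1-iodohex-3-ene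
Conditions: I2, PPh3, imidazole, CH2Cl2, 0 °C → rt
Reagents that add atoms: iodine, [I][I]
Why: Appel-type iodination (SN2 on the alkoxyphosphonium ion) converts the primary alcohol without touching the Z alkene.

Step 2
Reactants: 2 (Z)-1-iodohex-3-ene
Product: 3 [(Z)-hex-3-en-1-yl]triphenylphosphonium iodide
Conditions: PPh3, MeCN, reflux, 24 h
Reagents that add atoms: triphenylphosphine, c1ccc(cc1)P(c1ccccc1)c1ccccc1
Why: SN2 quaternisation of the primary iodide gives the Wittig salt that carries C15–C20 with the 17Z alkene already in place.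

### α-Chain enal

Step 3
Reactants: 4 (S)-5-(hydroxymethyl)dihydrofuran-2(3H)-one
Product: 5 (S)-5-oxotetrahydrofuran-2-carbaldehyde
Conditions: Dess–Martin periodinane, CH2Cl2, 0 °C → rt; used crude
Reagents that add atoms: none
Why: Dess–Martin oxidation of the primary alcohol is neutral and non-epimerising, so the future C4 stereocentre is kept.

Step 4
Reactants: 5 (S)-5-oxotetrahydrofuran-2-carbaldehyde
Product: 6 (S)-5-vinyldihydrofuran-2(3H)-one
Conditions: Ph3PCH3Br, KN(SiMe3)2, THF, 0 °C; ylide (1.05 equiv) added to 5 at −78 °C → 0 °C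
Reagents that add atoms: methyltriphenylphosphonium bromide, C[P+](c1ccccc1)(c1ccccc1)c1ccccc1.[Br-]
Why: Wittig methylenation is much faster at the aldehyde than at the lactone carbonyl, and inverse addition at low temperature protects the α-oxygenated stereocentre.

Step 5
Reactants: 6 (S)-5-vinyldihydrofuran-2(3H)-one
Product: 8 methyl (S)-4-hydroxyhex-5-enoate, via potassium (S)-4-hydroxyhex-5-enoate 7 (not isolated)
Conditions: KOH (1.0 equiv), MeOH/H2O, rt; evaporate; MeI, DMF, 0 °C → rt; used at once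
Reagents that add atoms: potassium hydroxide, [K+].[OH-]; iodomethane, IC
Why: saponification followed by SN2 O-methylation of the carboxylate gives the open hydroxy ester under neutral conditions that do not relactonise it; the stereocentre is not involved.

Step 6
Reactants: 8 methyl (S)-4-hydroxyhex-5-enoate
Product: 9 methyl (S)-4-[(tert-butyldimethylsilyl)oxy]hex-5-enoate
Conditions: TBSCl, imidazole, DMF, rt
Reagents that add atoms: tert-butyldimethylsilyl chloride, CC(C)(C)[Si](C)(C)Cl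
Why: silylation of the secondary allylic alcohol blocks relactonisation and protects O4 through the later enolate chemistry.

Step 7
Reactants: 9 methyl (S)-4-[(tert-butyldimethylsilyl)oxy]hex-5-enoate; 10 (E)-but-2-enal (crotonaldehyde, 5 equiv)
Product: 11 methyl (S,E)-4-[(tert-butyldimethylsilyl)oxy]-7-oxohept-5-enoate
Conditions: second-generation Hoveyda–Grubbs catalyst RuCl2(H2IMes)(=CH-C6H4-2-OiPr) (5 mol %), CH2Cl2, 40 °C
Reagents that add atoms: none
Why: olefin cross-metathesis between the hindered allylic silyl ether and the electron-poor enal is selective for the cross product and gives the thermodynamic 5E enal with loss of propene.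

### Ring and ω chain (main line)

Step 8
Reactants: 12 (R)-4-hydroxycyclopent-2-en-1-one
Product: 13 (R)-4-[(triethylsilyl)oxy]cyclopent-2-en-1-one
Conditions: TESCl, imidazole, CH2Cl2, 0 °C
Reagents that add atoms: chlorotriethylsilane, CC[Si](CC)(CC)Cl
Why: silylation gives a bulky but later selectively removable group that shields one face of the enone.

Step 9
Reactants: 13 (R)-4-[(triethylsilyl)oxy]cyclopent-2-en-1-one; 14 ethyl acetate
Product: 16 ethyl 2-[(1R,4R)-1-hydroxy-4-[(triethylsilyl)oxy]cyclopent-2-en-1-yl]acetate, via lithium enolate of ethyl acetate 15 (not isolated)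
Conditions: LiN(iPr)2, THF, −78 °C; then 13, −78 °C, 20 min; AcOH quench at −78 °C
Reagents that add atoms: none
Why: kinetic 1,2-aldol addition of the ester enolate to the enone carbonyl occurs on the face anti to OTES and so sets C12 (OH cis to OTES); the minor syn adduct is removed by chromatography.

Step 10
Reactants: 16 ethyl 2-[(1R,4R)-1-hydroxy-4-[(triethylsilyl)oxy]cyclopent-2-en-1-yl]acetate
Product: 17 ethyl 2-[(1R,4R)-1-[(tert-butyldimethylsilyl)oxy]-4-[(triethylsilyl)oxy]cyclopent-2-en-1-yl]acetate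
Conditions: TBSOTf, 2,6-lutidine, CH2Cl2, 0 °C → rt
Reagents that add atoms: tert-butyldimethylsilyl trifluoromethanesulfonate, CC(C)(C)[Si](C)(C)OS(=O)(=O)C(F)(F)F
Why: the silyl triflate silylates the hindered tertiary alcohol, which stops retro-aldol cleavage and gives a group that outlasts the secondary TES ether.

Step 11
Reactants: 17 ethyl 2-[(1R,4R)-1-[(tert-butyldimethylsilyl)oxy]-4-[(triethylsilyl)oxy]cyclopent-2-en-1-yl]acetate
Product: 18 2-[(1R,4R)-1-[(tert-butyldimethylsilyl)oxy]-4-[(triethylsilyl)oxy]cyclopent-2-en-1-yl]acetaldehyde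
Conditions: iBu2AlH (1.1 equiv), CH2Cl2, −78 °C; MeOH, then aq. potassium sodium tartrate
Reagents that add atoms: none
Why: partial hydride reduction of the β-silyloxy ester stops at the aldehyde because the tetrahedral aluminium hemiacetal is stable at −78 °C.

Step 12
Reactants: 18 2-[(1R,4R)-1-[(tert-butyldimethylsilyl)oxy]-4-[(triethylsilyl)oxy]cyclopent-2-en-1-yl]acetaldehyde; 3 [(Z)-hex-3-en-1-yl]triphenylphosphonium iodide
Product: 20 tert-butyldimethyl{[(1S,4R)-1-[(2Z,5Z)-octa-2,5-dien-1-yl]-4-[(triethylsilyl)oxy]cyclopent-2-en-1-yl]oxy}silane, via [(Z)-hex-3-en-1-ylidene]triphenylphosphorane 19 (not isolated)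
Conditions: 3, NaN(SiMe3)2, THF, −78 → 0 °C; then 18, −78 °C → rt
Reagents that add atoms: none
Why: the lithium-free Wittig reaction of a non-stabilised ylide forms the 14Z alkene under kinetic control and completes the skipped Z,Z-diene; the C1 descriptor changes only because the CIP priorities change.

Step 13
Reactants: 20 tert-butyldimethyl{[(1S,4R)-1-[(2Z,5Z)-octa-2,5-dien-1-yl]-4-[(triethylsilyl)oxy]cyclopent-2-en-1-yl]oxy}silane
Product: 21 (1R,4S)-4-[(tert-butyldimethylsilyl)oxy]-4-[(2Z,5Z)-octa-2,5-dien-1-yl]cyclopent-2-en-1-ol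
Conditions: PPTS (0.2 equiv), MeOH/CH2Cl2, 0 °C
Reagents that add atoms: none
Why: mild acid methanolysis removes the secondary TES ether far faster than the hindered tertiary TBS ether.

Step 14
Reactants: 21 (1R,4S)-4-[(tert-butyldimethylsilyl)oxy]-4-[(2Z,5Z)-octa-2,5-dien-1-yl]cyclopent-2-en-1-ol
Product: 22 (S)-4-[(tert-butyldimethylsilyl)oxy]-4-[(2Z,5Z)-octa-2,5-dien-1-yl]cyclopent-2-en-1-one
Conditions: Dess–Martin periodinane, CH2Cl2, 0 °C → rt
Reagents that add atoms: none
Why: oxidation of the allylic alcohol completes the 1,3-carbonyl transposition; the original stereocentre is erased after relaying its chirality to C12.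

Step 15
Reactants: 22 (S)-4-[(tert-butyldimethylsilyl)oxy]-4-[(2Z,5Z)-octa-2,5-dien-1-yl]cyclopent-2-en-1-one
Product: 23 (1R,4S,5S)-4-[(tert-butyldimethylsilyl)oxy]-4-[(2Z,5Z)-octa-2,5-dien-1-yl]-6-oxabicyclo[3.1.0]hexan-2-one
Conditions: 30% aq. H2O2, NaOH (0.2 equiv), MeOH, −20 → 0 °C
Reagents that add atoms: hydrogen peroxide, OO
Why: Weitz–Scheffer nucleophilic epoxidation attacks only the electron-poor enone alkene and leaves the skipped diene alone; the oxirane is expected anti to OTBS, and either epimer converges in step 16.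

Step 16
Reactants: 23 (1R,4S,5S)-4-[(tert-butyldimethylsilyl)oxy]-4-[(2Z,5Z)-octa-2,5-dien-1-yl]-6-oxabicyclo[3.1.0]hexan-2-one
Product: 26 (S)-2-bromo-4-[(tert-butyldimethylsilyl)oxy]-4-[(2Z,5Z)-octa-2,5-dien-1-yl]cyclopent-2-en-1-one, via bromohydrin 24 (not isolated), via bromohydrin mesylate 25 (not isolated)
Conditions: MgBr2·OEt2, Et2O/CH2Cl2, −20 → 0 °C; then Et3N, MsCl, 0 °C → rt
Reagents that add atoms: magnesium bromide diethyl etherate, Br[Mg]Br.CCOCC
Why: bromide opens the keto-epoxide by SN2 at the carbon α to the ketone (the β carbon is neopentyl), and mesylation with E1cB loss of the β-mesylate gives the 2-bromo-enone, the same logic as 4-halo-enone formation from 4,5-epoxy-3-keto steroids.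

### Coupling and end game

Step 17
Reactants: 26 (S)-2-bromo-4-[(tert-butyldimethylsilyl)oxy]-4-[(2Z,5Z)-octa-2,5-dien-1-yl]cyclopent-2-en-1-one; 11 methyl (S,E)-4-[(tert-butyldimethylsilyl)oxy]-7-oxohept-5-enoate
Product: 28 methyl (4S,5E)-7-[(5S)-3-bromo-5-[(tert-butyldimethylsilyl)oxy]-5-[(2Z,5Z)-octa-2,5-dien-1-yl]-2-oxocyclopent-3-en-1-yl]-4-[(tert-butyldimethylsilyl)oxy]-7-hydroxyhept-5-enoate (C7/C8 diastereomer mixture), via lithium dienolate 27 (not isolated)
Conditions: LiN(iPr)2 (1.05 equiv), THF, −78 °C, 15 min; then 11, −78 °C, 30 min; AcOH quench at −78 °C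
Reagents that add atoms: none
Why: kinetic α'-deprotonation gives the cross-conjugated lithium enolate, which adds 1,2 to the enal in a directed aldol reaction (known for the chloro analogues of this skeleton); the new C7 and C8 centres are erased in step 18.

Step 18
Reactants: 28 methyl (4S,5E)-7-[(5S)-3-bromo-5-[(tert-butyldimethylsilyl)oxy]-5-[(2Z,5Z)-octa-2,5-dien-1-yl]-2-oxocyclopent-3-en-1-yl]-4-[(tert-butyldimethylsilyl)oxy]-7-hydroxyhept-5-enoate
Product: 30 methyl (4S,5E,7Z)-7-[(5R)-3-bromo-5-[(tert-butyldimethylsilyl)oxy]-5-[(2Z,5Z)-octa-2,5-dien-1-yl]-2-oxocyclopent-3-en-1-ylidene]-4-[(tert-butyldimethylsilyl)oxy]hept-5-enoate, via C7 mesylate 29 (not isolated)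
Conditions: MsCl, Et3N (5 equiv), CH2Cl2, −20 °C → rt; 7Z isomer separated from 7E by silica chromatography/HPLC
Reagents that add atoms: none
Why: mesylation and E1cB elimination give the cross-conjugated dienone as a separable 7E/7Z mixture, in which the bulky C12 silyloxy group disfavours the 7E form; only the 7Z isomer is carried on.

Step 19
Reactants: 30 methyl (4S,5E,7Z)-7-[(5R)-3-bromo-5-[(tert-butyldimethylsilyl)oxy]-5-[(2Z,5Z)-octa-2,5-dien-1-yl]-2-oxocyclopent-3-en-1-ylidene]-4-[(tert-butyldimethylsilyl)oxy]hept-5-enoate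
Product: 31 methyl (4S,5E,7Z)-7-[(5R)-3-bromo-5-hydroxy-5-[(2Z,5Z)-octa-2,5-dien-1-yl]-2-oxocyclopent-3-en-1-ylidene]-4-hydroxyhept-5-enoate
Conditions: HF·pyridine, pyridine/THF, 0 °C → rt; NaHCO3 work-up
Reagents that add atoms: none
Why: buffered fluoride desilylation removes both TBS ethers without base (no Michael addition to the bromo-dienone) and without strong acid (no lactonisation of the γ-hydroxy ester or ionisation at C12).

## Compound list
1 | (Z)-hex-3-en-1-ol | CC/C=C\CCO | starting material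
2 | (Z)-1-iodohex-3-ene | CC/C=C\CCI | intermediate
3 | [(Z)-hex-3-en-1-yl]triphenylphosphonium iodide | CC/C=C\CC[P+](c1ccccc1)(c1ccccc1)c1ccccc1.[I-] | intermediate
4 | (S)-5-(hydroxymethyl)dihydrofuran-2(3H)-one | OC[C@@H]1CCC(=O)O1 | starting material
5 | (S)-5-oxotetrahydrofuran-2-carbaldehyde | O=C[C@@H]1CCC(=O)O1 | intermediate
6 | (S)-5-vinyldihydrofuran-2(3H)-one | C=C[C@@H]1CCC(=O)O1 | intermediate
7 | potassium (S)-4-hydroxyhex-5-enoate | [K+].[O-]C(=O)CC[C@H](O)C=C | intermediate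
8 | methyl (S)-4-hydroxyhex-5-enoate | COC(=O)CC[C@H](O)C=C | intermediate
9 | methyl (S)-4-[(tert-butyldimethylsilyl)oxy]hex-5-enoate | COC(=O)CC[C@H](O[Si](C)(C)C(C)(C)C)C=C | intermediate
10 | (E)-but-2-enal | C/C=C/C=O | starting material
11 | methyl (S,E)-4-[(tert-butyldimethylsilyl)oxy]-7-oxohept-5-enoate | COC(=O)CC[C@H](O[Si](C)(C)C(C)(C)C)/C=C/C=O | intermediate
12 | (R)-4-hydroxycyclopent-2-en-1-one | O=C1C=C[C@H](O)C1 | starting material
13 | (R)-4-[(triethylsilyl)oxy]cyclopent-2-en-1-one | O=C1C=C[C@H](O[Si](CC)(CC)CC)C1 | intermediate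
14 | ethyl acetate | CCOC(C)=O | starting material
15 | lithium enolate of ethyl acetate (lithium 1-ethoxyethen-1-olate) | [Li]OC(=C)OCC | intermediate
16 | ethyl 2-[(1R,4R)-1-hydroxy-4-[(triethylsilyl)oxy]cyclopent-2-en-1-yl]acetate (OH cis to OTES) | CCOC(=O)C[C@@]1(O)C=C[C@H](O[Si](CC)(CC)CC)C1 | intermediate
17 | ethyl 2-[(1R,4R)-1-[(tert-butyldimethylsilyl)oxy]-4-[(triethylsilyl)oxy]cyclopent-2-en-1-yl]acetate | CCOC(=O)C[C@@]1(O[Si](C)(C)C(C)(C)C)C=C[C@H](O[Si](CC)(CC)CC)C1 | intermediate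
18 | 2-[(1R,4R)-1-[(tert-butyldimethylsilyl)oxy]-4-[(triethylsilyl)oxy]cyclopent-2-en-1-yl]acetaldehyde | O=CC[C@@]1(O[Si](C)(C)C(C)(C)C)C=C[C@H](O[Si](CC)(CC)CC)C1 | intermediate
19 | [(Z)-hex-3-en-1-ylidene]triphenylphosphorane | CC/C=C\CC=P(c1ccccc1)(c1ccccc1)c1ccccc1 | intermediate
20 | tert-butyldimethyl{[(1S,4R)-1-[(2Z,5Z)-octa-2,5-dien-1-yl]-4-[(triethylsilyl)oxy]cyclopent-2-en-1-yl]oxy}silane | CC/C=C\C/C=C\C[C@@]1(O[Si](C)(C)C(C)(C)C)C=C[C@H](O[Si](CC)(CC)CC)C1 | intermediate
21 | (1R,4S)-4-[(tert-butyldimethylsilyl)oxy]-4-[(2Z,5Z)-octa-2,5-dien-1-yl]cyclopent-2-en-1-ol | CC/C=C\C/C=C\C[C@@]1(O[Si](C)(C)C(C)(C)C)C=C[C@H](O)C1 | intermediate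
22 | (S)-4-[(tert-butyldimethylsilyl)oxy]-4-[(2Z,5Z)-octa-2,5-dien-1-yl]cyclopent-2-en-1-one | CC/C=C\C/C=C\C[C@@]1(O[Si](C)(C)C(C)(C)C)C=CC(=O)C1 | intermediate
23 | (1R,4S,5S)-4-[(tert-butyldimethylsilyl)oxy]-4-[(2Z,5Z)-octa-2,5-dien-1-yl]-6-oxabicyclo[3.1.0]hexan-2-one (oxirane anti to OTBS; the syn epimer converges) | CC/C=C\C/C=C\C[C@@]1(O[Si](C)(C)C(C)(C)C)[C@H]2O[C@H]2C(=O)C1 | intermediate
24 | (2S,3R,4S)-2-bromo-4-[(tert-butyldimethylsilyl)oxy]-3-hydroxy-4-[(2Z,5Z)-octa-2,5-dien-1-yl]cyclopentan-1-one (present as its bromomagnesium alkoxide) | CC/C=C\C/C=C\C[C@@]1(O[Si](C)(C)C(C)(C)C)[C@@H](O)[C@H](Br)C(=O)C1 | intermediate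
25 | (1R,2S,5S)-2-bromo-5-[(tert-butyldimethylsilyl)oxy]-5-[(2Z,5Z)-octa-2,5-dien-1-yl]-3-oxocyclopentyl methanesulfonate | CC/C=C\C/C=C\C[C@@]1(O[Si](C)(C)C(C)(C)C)[C@@H](OS(C)(=O)=O)[C@H](Br)C(=O)C1 | intermediate
26 | (S)-2-bromo-4-[(tert-butyldimethylsilyl)oxy]-4-[(2Z,5Z)-octa-2,5-dien-1-yl]cyclopent-2-en-1-one | CC/C=C\C/C=C\C[C@@]1(O[Si](C)(C)C(C)(C)C)C=C(Br)C(=O)C1 | intermediate
27 | lithium cross-conjugated dienolate of 26 | CC/C=C\C/C=C\C[C@@]1(O[Si](C)(C)C(C)(C)C)C=C(Br)C(O[Li])=C1 | intermediate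
28 | methyl (4S,5E)-7-[(5S)-3-bromo-5-[(tert-butyldimethylsilyl)oxy]-5-[(2Z,5Z)-octa-2,5-dien-1-yl]-2-oxocyclopent-3-en-1-yl]-4-[(tert-butyldimethylsilyl)oxy]-7-hydroxyhept-5-enoate (C7/C8 diastereomer mixture, left undefined in the SMILES) | CC/C=C\C/C=C\C[C@@]1(O[Si](C)(C)C(C)(C)C)C=C(Br)C(=O)C1C(O)/C=C/[C@@H](O[Si](C)(C)C(C)(C)C)CCC(=O)OC | intermediate
29 | C7 methanesulfonate of 28 (same diastereomer mixture) | CC/C=C\C/C=C\C[C@@]1(O[Si](C)(C)C(C)(C)C)C=C(Br)C(=O)C1C(OS(C)(=O)=O)/C=C/[C@@H](O[Si](C)(C)C(C)(C)C)CCC(=O)OC | intermediate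
30 | methyl (4S,5E,7Z)-7-[(5R)-3-bromo-5-[(tert-butyldimethylsilyl)oxy]-5-[(2Z,5Z)-octa-2,5-dien-1-yl]-2-oxocyclopent-3-en-1-ylidene]-4-[(tert-butyldimethylsilyl)oxy]hept-5-enoate | CC/C=C\C/C=C\C[C@@]1(O[Si](C)(C)C(C)(C)C)C=C(Br)C(=O)/C1=C\C=C\[C@@H](O[Si](C)(C)C(C)(C)C)CCC(=O)OC | intermediate
31 | methyl (4S,5E,7Z)-7-[(5R)-3-bromo-5-hydroxy-5-[(2Z,5Z)-octa-2,5-dien-1-yl]-2-oxocyclopent-3-en-1-ylidene]-4-hydroxyhept-5-enoate (CNP0168693.1) | CC/C=C\C/C=C\C[C@@]1(O)C=C(Br)C(=O)/C1=C\C=C\[C@@H](O)CCC(=O)OC | target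

## Totals
Total step count: 19 (steps 1–2 ω-chain salt, steps 3–7 α-chain enal, steps 8–19 main line).
Longest linear sequence: 12 steps (steps 8–19, from 12 to 31).

## Three steps most likely to fail

**Step 18 (geometry of C7=C8).** The E1cB elimination is not stereospecific and may favour the 7E isomer. Fallback, setting out from 28 and coming back at 30: 28 is dehydrated as in step 18 and the unwanted geometric isomer, the (7E)-dienone F1, is collected. F1 is then irradiated (350 nm, degassed benzene, 10 °C), which excites only the cross-conjugated dienone and equilibrates the exocyclic alkene to a photostationary 7E/7Z mixture. 30 is separated and F1 is resubmitted, so the geometry is set by photoisomerisation and not by the elimination.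

**Step 16 (bromo-enone from the keto-epoxide beside a skipped diene).** The opening could take the wrong regiochemistry, or the dehydration could stall. Fallback, setting out from 18 and coming back at 26: bromine is introduced before the skipped diene exists. 18 with PPTS and HC(OMe)3 in MeOH gives, by acetalisation and loss of the TES group in one operation, the acetal alcohol F2. Dess–Martin oxidation gives the acetal enone F3. Br2 in CH2Cl2 at −78 °C adds to the only alkene to give the trans-dibromide F4, which loses HBr on addition of Et3N to give the bromo-enone acetal F5. Aqueous oxalic acid in THF frees the bromo-enone aldehyde F6. A salt-free Wittig reaction of F6 with ylide 19 at −78 °C, where the aldehyde is far more reactive than the hindered enone carbonyl, gives 26.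

**Step 9 (1,2-addition that sets C12).** Facial selectivity may be modest, and 1,4-addition or enolisation with loss of silanolate can compete. Fallback, setting out from 13 and coming back at 18: CH2=CHCH2MgBr in THF at −78 °C adds 1,2 and irreversibly, anti to OTES, to give the allyl carbinol F7. TBSOTf/2,6-lutidine gives the bis-silyl ether F8. OsO4 (2 mol %) with N-methylmorpholine N-oxide dihydroxylates only the monosubstituted alkene, since the ring alkene is flanked by two oxygenated carbons, one of them quaternary, to give the diol F9. NaIO4 cleaves F9 to 18.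

## Further compounds
F1 | step 18 | methyl (4S,5E,7E)-7-[(5R)-3-bromo-5-[(tert-butyldimethylsilyl)oxy]-5-[(2Z,5Z)-octa-2,5-dien-1-yl]-2-oxocyclopent-3-en-1-ylidene]-4-[(tert-butyldimethylsilyl)oxy]hept-5-enoate | CC/C=C\C/C=C\C[C@@]1(O[Si](C)(C)C(C)(C)C)C=C(Br)C(=O)/C1=C/C=C/[C@@H](O[Si](C)(C)C(C)(C)C)CCC(=O)OC
F2 | step 16 | (1R,4R)-4-[(tert-butyldimethylsilyl)oxy]-4-(2,2-dimethoxyethyl)cyclopent-2-en-1-ol | COC(OC)C[C@@]1(O[Si](C)(C)C(C)(C)C)C=C[C@H](O)C1
F3 | step 16 | (S)-4-[(tert-butyldimethylsilyl)oxy]-4-(2,2-dimethoxyethyl)cyclopent-2-en-1-one | COC(OC)C[C@@]1(O[Si](C)(C)C(C)(C)C)C=CC(=O)C1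
F4 | step 16 | (4S)-2,3-dibromo-4-[(tert-butyldimethylsilyl)oxy]-4-(2,2-dimethoxyethyl)cyclopentan-1-one (trans-dibromide, C2/C3 epimer mixture) | COC(OC)C[C@@]1(O[Si](C)(C)C(C)(C)C)C(Br)C(Br)C(=O)C1
F5 | step 16 | (S)-2-bromo-4-[(tert-butyldimethylsilyl)oxy]-4-(2,2-dimethoxyethyl)cyclopent-2-en-1-one | COC(OC)C[C@@]1(O[Si](C)(C)C(C)(C)C)C=C(Br)C(=O)C1
F6 | step 16 | 2-[(1S)-3-bromo-1-[(tert-butyldimethylsilyl)oxy]-4-oxocyclopent-2-en-1-yl]acetaldehyde | O=CC[C@@]1(O[Si](C)(C)C(C)(C)C)C=C(Br)C(=O)C1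
F7 | step 9 | (1S,4R)-1-(prop-2-en-1-yl)-4-[(triethylsilyl)oxy]cyclopent-2-en-1-ol | C=CC[C@@]1(O)C=C[C@H](O[Si](CC)(CC)CC)C1
F8 | step 9 | tert-butyldimethyl{[(1S,4R)-1-(prop-2-en-1-yl)-4-[(triethylsilyl)oxy]cyclopent-2-en-1-yl]oxy}silane | C=CC[C@@]1(O[Si](C)(C)C(C)(C)C)C=C[C@H](O[Si](CC)(CC)CC)C1
F9 | step 9 | 3-[(1S,4R)-1-[(tert-butyldimethylsilyl)oxy]-4-[(triethylsilyl)oxy]cyclopent-2-en-1-yl]propane-1,2-diol (epimer mixture at the new carbinol) | OCC(O)C[C@@]1(O[Si](C)(C)C(C)(C)C)C=C[C@H](O[Si](CC)(CC)CC)C1
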